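**Assumptions (one line each)**
- The target is the 2,3-trans-(2S,3S) dihydrobenzofuran. I worked out the CIP descriptors from the SMILES and checked the trans relationship geometrically.
- The sulfide enantiomer that gives the (2S,3S) product is chosen by trial.
- The 4-OH of 2,4,6-trihydroxybenzaldehyde is the most acidic phenol, because the 2,6-OH groups are chelated to the CHO. It is therefore triflated selectively.

## Retrosynthetic overview
1. The target comes from global MOM removal from a penta-MOM trans-2,3-diaryl-dihydrobenzofuran.
2. The furan ring, with both stereocentres and the C2–C3 and C2–O bonds, is formed last. This is done by a chiral-sulfide-catalysed [4+1] annulation of an o-quinone methide with a benzylic sulfonium ylide.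
3. The o-quinone methide is generated by fluoride from a 2-silyloxy benzhydryl sulfone. The sulfone comes from a benzhydrol, made by adding 3,5-bis(MOMO)phenyllithium to a stilbene-aldehyde.
4. The stilbene-aldehyde comes from a Heck reaction of protected 4-vinylguaiacol with the 4-triflate of phloroglucinaldehyde.
5. All arenes are pre-formed. The stilbene C=C forms first, and the dihydrobenzofuran ring forms last.

## Route

**Step 1**
Reactants: 1 (2,4,6-trihydroxybenzaldehyde); 2 (N-phenylbis(triflimide), PhNTf2)
Product: 3 (2,6-dihydroxy-4-(triflyloxy)benzaldehyde)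
Conditions: 2 (1.0 equiv), i-Pr2NEt (1.1 equiv), DMF, –10 → 25 °C
Reagents that add atoms: PhNTf2, O=S(=O)(C(F)(F)F)N(c1ccccc1)S(=O)(=O)C(F)(F)F (gives Tf)
Why: Chemoselective O-triflation. Only the acidic, unchelated 4-OH reacts, and the 2,6-OH groups stay H-bonded to the CHO.

**Step 2**
Reactants: 3; 4 (chloromethyl methyl ether, MOMCl)
Product: 5 (2-hydroxy-6-(methoxymethoxy)-4-(triflyloxy)benzaldehyde)
Conditions: 4 (1.0 equiv), i-Pr2NEt, CH2Cl2, 0 °C
Reagents that add atoms: MOMCl, COCCl (gives MOM)
Why: Mono-MOM protection of one of two equivalent phenols. The remaining OH is locked by an H-bond to the CHO, which disfavours the second protection.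

**Step 3**
Reactants: 5; 6 (TBSCl)
Product: 7 (2-(TBSO)-6-(MOMO)-4-(triflyloxy)benzaldehyde)
Conditions: 6 (1.5 equiv), imidazole, DMF, 50 °C
Reagents that add atoms: TBSCl, CC(C)(C)[Si](C)(C)Cl (gives TBS)
Why: Silylation of the chelated OH gives an ortho-protected aldehyde. This OTBS is the fluoride-labile trigger for the later o-quinone methide.

**Step 4**
Reactants: 8 (4-vinylguaiacol, 2-methoxy-4-vinylphenol); 4
Product: 9 (4-(methoxymethoxy)-3-methoxystyrene)
Conditions: 4 (1.1 equiv), i-Pr2NEt, CH2Cl2, 0 → 25 °C, BHT (cat.)
Reagents that add atoms: MOMCl, COCCl (gives MOM)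
Why: Standard MOM protection of a phenol.

**Step 5**
Reactants: 7; 9
Product: 10 ((E)-2-(TBSO)-6-(MOMO)-4-[2-(4-MOMO-3-methoxyphenyl)vinyl]benzaldehyde)
Conditions: 9 (1.5 equiv), Pd(OAc)2 (5 mol%), dppp (6 mol%), i-Pr2NEt (3 equiv), DMF, 100 °C
Reagents that add atoms: none
Why: Mizoroki–Heck reaction of an aryl triflate activated by the para-CHO gives the E-stilbene. The protecting groups are Pd-inert.

**Step 6**
Reactants: 11 (5-bromoresorcinol, 1-bromo-3,5-dihydroxybenzene); 4
Product: 12 (1-bromo-3,5-bis(MOMO)benzene)
Conditions: NaH (2.5 equiv), THF/DMF, 0 °C; 4 (2.4 equiv), 0 → 25 °C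
Reagents that add atoms: MOMCl, COCCl (gives MOM)
Why: Double Williamson-type O-alkylation.

**Step 7**
Reactants: 12; 10
Product: 13 (racemic benzhydrol, [3,5-bis(MOMO)phenyl][2-(TBSO)-6-(MOMO)-4-(E)-styrylaryl]methanol)
Conditions: 12 (1.4 equiv), t-BuLi (2.8 equiv), THF, –78 °C, 20 min; then 10 in THF, –78 °C, 1 h; cold aqueous NH4Cl; crude used directly
Reagents that add atoms: none (H on work-up)
Why: Halogen–lithium exchange followed by 1,2-addition to the aldehyde. This benzhydrol is prone to ionise, so it is not chromatographed.

**Step 8**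
Reactants: 13; 14 (p-toluenesulfinic acid)
Product: 15 (racemic benzhydryl p-tolyl sulfone)
Conditions: 14 (1.5 equiv), CH2Cl2, MgSO4, 0 → 25 °C
Reagents that add atoms: p-toluenesulfinic acid, Cc1ccc(cc1)S(=O)O (gives Ts)
Why: SN1 substitution of the strongly stabilised 2,6-dioxygenated benzhydryl cation gives a bench-stable o-quinone methide precursor. The carbinol stereocentre is destroyed here and is irrelevant.

**Step 9**
Reactants: 16 (vanillyl alcohol); 4
Product: 17 (4-(MOMO)-3-methoxybenzyl alcohol)
Conditions: K2CO3 (1.1 equiv), 4 (1.05 equiv), acetone, 0 → 25 °C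
Reagents that add atoms: MOMCl, COCCl (gives MOM)
Why: Carbonate deprotonates only the phenol, so it is alkylated selectively over the primary alcohol.

**Step 10**
Reactants: 17; 18 (CBr4)
Product: 19 (4-(MOMO)-3-methoxybenzyl bromide)
Conditions: 18 (1.2 equiv), PPh3 (1.2 equiv), CH2Cl2, 0 °C, 30 min; filter through a short silica plug; use at once
Reagents that add atoms: CBr4, BrC(Br)(Br)Br (gives Br)
Why: Neutral Appel bromination leaves the acid-labile MOM group intact.

**Step 11 (key step)**
Reactants: 15; 19; 20 (chiral sulfide catalyst, trans-2,5-dimethylthiolane of the handedness that delivers (2S,3S)-21)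
Product: 21 (penta-MOM (2S,3S)-trans-2,3-diaryl-6-styryl-dihydrobenzofuran)
Conditions: 15 (1.0 equiv), 19 (1.5 equiv), 20 (20 mol%), CsF (2.0 equiv), Cs2CO3 (2.0 equiv), MeCN (0.03 M), 4 Å MS, 30 °C, 24 h
Reagents that add atoms: none (19 is a reactant; the sulfide is a catalyst)
Why: Fluoride removes the aryl TBS group, and the phenoxide expels p-tolylsulfinate to give the o-quinone methide. Sulfide 20 and bromide 19 form a benzylic sulfonium salt, and Cs2CO3 converts it to the ylide. The ylide adds 1,4 to the quinone methide carbon, with the chiral sulfonium controlling the enantioface and the anti-betaine leading to trans. The phenoxide then displaces the sulfonium by 5-exo-tet, inverting that carbon, which releases 20 and closes the ring. This is a sulfide-catalysed ylide [4+1] annulation.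
Proposed new method: Catalytic enantioselective [4+1] annulation of a highly electron-rich, fluoride-unmasked o-quinone methide with a catalytically generated semistabilised benzylic sulfonium ylide. The mechanistic reasoning is that the ylide carbon is set by the catalyst-controlled addition, and ring closure by sulfide displacement fixes trans-2,3. The closest known reactions are racemic stoichiometric sulfonium-ylide [4+1] annulations of o-quinone methides and sulfide-catalysed asymmetric ylide epoxidation/cyclopropanation.

**Step 12**
Reactants: 21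
Product: 22 (Bisisorhapontigenin B)
Conditions: ZnBr2 (15 equiv), n-PrSH (15 equiv), CH2Cl2, 0 → 25 °C, 30 min
Reagents that add atoms: none (H only)
Why: Thiophilic Lewis-acid MOM cleavage in a non-protic medium at low temperature spares the acid-sensitive benzylic C2–O bond, the E-stilbene and the stereocentres. C3–H is not epimerised, so configuration is retained.

## Self-check
- **Structure:** The product has a 2,3-dihydrobenzofuran with C2-(4-hydroxy-3-methoxyphenyl), C3-(3,5-dihydroxyphenyl), 4-OH and 6-[(E)-4-hydroxy-3-methoxystyryl]. The benzaldehyde carbons map as C1 → C3a, the OTBS carbon → C7a (ring O), the OMOM carbon → C4-OH, and the styryl carbon → C6, para to C3a. This matches the target SMILES.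
- **Atoms and functional groups:** Every atom is accounted for from step to step. TBS is lost only in step 11, and MOM groups are lost only in step 12. No step touches the styryl C=C (E).
- **Stereochemistry:** Both stereocentres are formed together in step 11, set by catalyst and ring closure, and nothing later touches them.

## Compound list
1 | 2,4,6-trihydroxybenzaldehyde | O=Cc1c(O)cc(O)cc1O | starting material
2 | N-phenylbis(trifluoromethanesulfonimide) | O=S(=O)(C(F)(F)F)N(c1ccccc1)S(=O)(=O)C(F)(F)F | starting material
3 | 2,6-dihydroxy-4-(triflyloxy)benzaldehyde | O=Cc1c(O)cc(OS(=O)(=O)C(F)(F)F)cc1O | intermediate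
4 | chloromethyl methyl ether (MOMCl) | COCCl | starting material
5 | 2-hydroxy-6-(MOMO)-4-(triflyloxy)benzaldehyde | O=Cc1c(O)cc(OS(=O)(=O)C(F)(F)F)cc1OCOC | intermediate
6 | tert-butyldimethylsilyl chloride | CC(C)(C)[Si](C)(C)Cl | starting material
7 | 2-(TBSO)-6-(MOMO)-4-(triflyloxy)benzaldehyde | O=Cc1c(O[Si](C)(C)C(C)(C)C)cc(OS(=O)(=O)C(F)(F)F)cc1OCOC | intermediate
8 | 4-vinylguaiacol (2-methoxy-4-vinylphenol) | C=Cc1ccc(O)c(OC)c1 | starting material
9 | 4-(MOMO)-3-methoxystyrene | C=Cc1ccc(OCOC)c(OC)c1 | intermediate
10 | (E)-stilbene aldehyde | O=Cc1c(O[Si](C)(C)C(C)(C)C)cc(/C=C/c2ccc(OCOC)c(OC)c2)cc1OCOC | intermediate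
11 | 5-bromoresorcinol | Oc1cc(O)cc(Br)c1 | starting material
12 | 1-bromo-3,5-bis(MOMO)benzene | COCOc1cc(Br)cc(OCOC)c1 | intermediate
13 | racemic benzhydrol | COCOc1cc(cc(OCOC)c1)C(O)c1c(O[Si](C)(C)C(C)(C)C)cc(/C=C/c2ccc(OCOC)c(OC)c2)cc1OCOC | intermediate
14 | p-toluenesulfinic acid | Cc1ccc(cc1)S(=O)O | starting material
15 | racemic benzhydryl p-tolyl sulfone | Cc1ccc(cc1)S(=O)(=O)C(c1cc(OCOC)cc(OCOC)c1)c1c(O[Si](C)(C)C(C)(C)C)cc(/C=C/c2ccc(OCOC)c(OC)c2)cc1OCOC | intermediate
16 | vanillyl alcohol | COc1cc(CO)ccc1O | starting material
17 | 4-(MOMO)-3-methoxybenzyl alcohol | COCOc1ccc(CO)cc1OC | intermediate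
18 | carbon tetrabromide | BrC(Br)(Br)Br | starting material
19 | 4-(MOMO)-3-methoxybenzyl bromide | COCOc1ccc(CBr)cc1OC | intermediate
20 | trans-2,5-dimethylthiolane (catalyst; one enantiomer, hand not drawn) | CC1CCC(C)S1 | starting material (catalyst)
21 | penta-MOM (2S,3S)-trans-dihydrobenzofuran | COc1cc(/C=C/c2cc(OCOC)c3c(c2)O[C@H](c2ccc(OCOC)c(OC)c2)[C@H]3c2cc(OCOC)cc(OCOC)c2)ccc1OCOC | intermediate
22 | Bisisorhapontigenin B | COc1cc(/C=C/c2cc(O)c3c(c2)O[C@H](c2ccc(O)c(OC)c2)[C@H]3c2cc(O)cc(O)c2)ccc1O | target

## Step count
- Total steps: 12.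
- Longest linear sequence: 8 (steps 1, 2, 3, 5, 7, 8, 11, 12).

## Three steps most likely to fail
1. **Step 11 (proposed new step).** The quinone methide is strongly electron-rich, so it is a weak electrophile. It may also be intercepted by the sulfide catalyst, by the styryl group of a second molecule (hetero-Diels–Alder), or lose ee through reversible ylide addition.
   - Fallback (known chemistry): run the racemic trans [4+1] with the pre-formed Me2S-derived sulfonium salt of 19 (known racemic sulfonium-ylide [4+1] of o-quinone methides), then resolve 21 by preparative chiral-stationary-phase HPLC.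
2. **Step 8 (sulfone formation).** The benzhydryl cation is so stabilised that the benzhydrol or sulfone may ionise, decompose or lose MOM groups.
   - Fallback: skip the sulfone. Quench the step-7 alkoxide in situ with methyl chloroformate to give the benzhydryl carbonate, and use fluoride-triggered 1,4-elimination of that carbonate as the o-quinone methide precursor in step 11.
3. **Step 12 (global deprotection).** Five MOM groups must be removed without ring-opening of the benzylic C2–O bond, which is acid-prone, or isomerisation of the stilbene.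
   - Fallback: use a non-protic cleavage mechanism, TMSOTf/2,2′-bipyridyl (silyl transfer to the MOM oxygen, then aqueous hydrolysis of the pyridinium intermediate), at –20 °C instead of the ZnBr2/thiol method.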